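**Retrosynthetic overview**
1. Target 25 ⇒ reagent-controlled syn boron aldol of pentan-3-one with the 2-(epoxycyclohexenyl)acrolein 21 (sets C4/C5 of the side chain).
2. 21 ⇒ site- and face-selective epoxidation of cyclohexadiene 20; 20 ⇒ α-methylenation of aldehyde 19.
3. 19 ⇒ amine-catalysed asymmetric 6π-electrocyclisation of the (3E,5Z,7E)-trienal 18 (forms the carbocycle and both ring stereocentres).
4. 18 ⇒ Negishi coupling of (Z)-dienyl iodide 11 with the alkenylzinc from pent-3-yn-1-ol; 11 ⇒ vinylogous aldol condensation of ethylpyranone 4 with (Z)-3-iodo-2-methylacrolein 8.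
5. Ring order: γ-pyranone first (from dione 1), cyclohexadiene second (6π closure), oxirane last.

Assumptions: compounds 1, 5, 12 and 22 are taken as catalogue chemicals. Deprotonated forms of numbered compounds and catalyst-bound species inside catalytic cycles are not numbered separately. Cyclopentadienyl ligands are written σ-bonded in SMILES. The stereocentres in 2, 9 and 10 are unselective and are destroyed again.

**Step 1**
Reactants: 1 4-methylheptane-3,5-dione
Product: 3 6-ethyl-4-hydroxy-3,5-dimethyl-2H-pyran-2-one, via diketo ester 2 (not isolated)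
Conditions: LDA (3.1 equiv), THF, −78 → 0 °C; (MeO)2CO, 0 °C → rt; aq. HCl; crude, DBU, PhMe, 90 °C
Reagents that add atoms: dimethyl carbonate COC(=O)OC
Why: Harris-type dianion chemistry, in which the 1,3-dianion of the β-diketone is C-acylated at its terminal carbanion (Claisen) and DBU then drives enol-lactonisation of 2 with loss of methanol to the 4-hydroxy-2-pyranone.

**Step 2**
Reactants: 3 6-ethyl-4-hydroxy-3,5-dimethyl-2H-pyran-2-one
Product: 4 2-ethyl-6-methoxy-3,5-dimethyl-4H-pyran-4-one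
Conditions: MeOTf, CH2Cl2, 0 °C → rt; aq. NaHCO3
Reagents that add atoms: methyl triflate COS(=O)(=O)C(F)(F)F
Why: Hard O-methylation of the neutral hydroxypyranone takes place at the lactone carbonyl oxygen (via a 2-methoxy-4-hydroxypyrylium ion), which gives the α-methoxy-γ-pyranone regioisomer.

**Step 3**
Reactants: 5 prop-2-yn-1-ol
Product: 7 (Z)-3-iodo-2-methylprop-2-en-1-ol, via oxamagnesole 6 (not isolated)
Conditions: MeMgBr (2.5 equiv), CuI (10 mol%), THF, −10 °C → rt; I2, −40 → 0 °C; aq. NH4Cl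
Reagents that add atoms: methylmagnesium bromide C[Mg]Br; iodine II
Why: Copper-catalysed anti-carbomagnesiation of the propargylic alkoxide (Duboudin–Normant) places methyl on C2 and magnesium on C3 cis to CH2O in chelate 6, and iodinolysis with retention gives the Z iodide.

**Step 4**
Reactants: 7 (Z)-3-iodo-2-methylprop-2-en-1-ol
Product: 8 (Z)-3-iodo-2-methylprop-2-enal
Conditions: MnO2, CH2Cl2, rt, dark; used at once
Reagents that add atoms: none
Why: Neutral allylic oxidation with activated MnO2 leaves the Z iodoalkene untouched.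

**Step 5**
Reactants: 4 2-ethyl-6-methoxy-3,5-dimethyl-4H-pyran-4-one; 8 (Z)-3-iodo-2-methylprop-2-enal
Product: 11 2-[(2E,4Z)-5-iodo-4-methylpenta-2,4-dien-2-yl]-6-methoxy-3,5-dimethyl-4H-pyran-4-one, via lithium aldolate 9 (not isolated), via mesylate 10 (not isolated)
Conditions: LiHMDS, THF, −78 °C; 8; MsCl, −78 → 0 °C; DBU, 0 °C → rt, dark
Reagents that add atoms: none
Why: Vinylogous aldol addition of the γ-lithiated ethylpyranone (extended dienolate) to the aldehyde, followed by in-situ mesylation and E1cB elimination, gives the conjugated E alkene (pyranone trans to the chain) while the Z iodoalkene is retained.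

**Step 6**
Reactants: 12 pent-3-yn-1-ol
Product: 13 tert-butyldimethyl(pent-3-yn-1-yloxy)silane
Conditions: TBSCl, imidazole, CH2Cl2, rt
Reagents that add atoms: tert-butyldimethylsilyl chloride CC(C)(C)[Si](C)(C)Cl
Why: Standard silylation, which prevents alkoxide-directed (proximal) hydrozirconation in the next step.

**Step 7**
Reactants: 13 tert-butyldimethyl(pent-3-yn-1-yloxy)silane; 11 2-[(2E,4Z)-5-iodo-4-methylpenta-2,4-dien-2-yl]-6-methoxy-3,5-dimethyl-4H-pyran-4-one
Product: 16 2-[(2E,4Z,6E)-9-(tert-butyldimethylsilyloxy)-4,6-dimethylnona-2,4,6-trien-2-yl]-6-methoxy-3,5-dimethyl-4H-pyran-4-one, via alkenylzirconocene 14 (not isolated), via alkenylzinc chloride 15 (not isolated)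
Conditions: Cp2Zr(H)Cl (2 equiv), THF, 50 °C; ZnCl2, 0 °C; 11, Pd(PPh3)4 (5 mol%), rt, dark
Reagents that add atoms: none
Why: Syn hydrozirconation with excess Schwartz reagent equilibrates to zirconium on the methyl-bearing carbon, and Zr→Zn transmetalation with Negishi coupling proceeds with retention at both partners to give the (E,Z,E)-triene at room temperature, where thermal 6π closure of such trienes is slow.

**Step 8**
Reactants: 16 the triene silyl ether
Product: 17 2-[(2E,4Z,6E)-9-hydroxy-4,6-dimethylnona-2,4,6-trien-2-yl]-6-methoxy-3,5-dimethyl-4H-pyran-4-one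
Conditions: TBAF, THF, 0 °C
Reagents that add atoms: none
Why: Fluoride-induced desilylation frees the primary alcohol without touching the polyene.

**Step 9**
Reactants: 17 the triene alcohol
Product: 18 (3E,5Z,7E)-8-(6-methoxy-3,5-dimethyl-4-oxo-4H-pyran-2-yl)-4,6-dimethylnona-3,5,7-trienal
Conditions: Dess–Martin periodinane, NaHCO3, CH2Cl2, 0 °C; crude used at once
Reagents that add atoms: none
Why: Buffered Dess–Martin oxidation gives the β,γ-unsaturated aldehyde under conditions too mild to shift or isomerise the double bonds.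

**Step 10**
Reactants: 18 the (3E,5Z,7E)-trienal
Product: 20 2-[(1S,6R)-6-(6-methoxy-3,5-dimethyl-4-oxo-4H-pyran-2-yl)-2,4,6-trimethylcyclohexa-2,4-dien-1-yl]prop-2-enal, via cyclohexadienylacetaldehyde 19 (not isolated)
Conditions: (S)-2-[bis(3,5-bis(trifluoromethyl)phenyl)(trimethylsilyloxy)methyl]pyrrolidine (20 mol%), PhCO2H (20 mol%), CHCl3 (0.02 M), 0 °C → rt, dark; then 37% aq. HCHO, pyrrolidine (10 mol%), EtCO2H (10 mol%), i-PrOH, 40 °C
Reagents that add atoms: formaldehyde C=O
Why: Proposed new method: condensation of the β,γ-unsaturated aldehyde with the chiral secondary amine gives a linear push–pull tetraenamine (amine donor at one end, pyranone acceptor at the other) whose zwitterionic limit makes C3–C8 bond formation a vinylogous iminium/dienolate ring closure, so the otherwise thermally slow disrotatory 6π-electrocyclisation of the (E,Z,E)-triene should run at or below room temperature with negligible racemic background; disrotation puts the pyranonyl group cis to the side chain, and the C(Ar)2OTMS group shields one face of the enamine at the bond-forming carbon to give (1S,6R), the closest known reaction types being β-additions to enal iminium ions, trienamine-activated cycloadditions and Lewis-acid-accelerated 6π-electrocyclisations; hydrolysis releases 19, which is converted in the same pot to 20 by the known amine-catalysed α-methylenation (Mannich/elimination).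

**Step 11**
Reactants: 20 the cyclohexadienyl acrolein
Product: 21 2-[(1R,4R,5S,6S)-4-(6-methoxy-3,5-dimethyl-4-oxo-4H-pyran-2-yl)-2,4,6-trimethyl-7-oxabicyclo[4.1.0]hept-2-en-5-yl]prop-2-enal
Conditions: DMDO (1.05 equiv), acetone, −40 → −20 °C
Reagents that add atoms: dimethyldioxirane CC1(C)OO1
Why: Neutral electrophilic epoxidation attacks the electron-rich ring alkene remote from the quaternary carbon, on the face anti to the pseudoaxial acrolein substituent of the neighbouring carbon, which sets the two oxirane stereocentres; the enal C=C and the pyranone are electron-poor and the vinyl epoxide survives the acid-free conditions.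

**Step 12**
Reactants: 21 the epoxy enal; 22 pentan-3-one
Product: 25 (4R,5R)-5-hydroxy-6-[(1R,4R,5R,6S)-4-(6-methoxy-3,5-dimethyl-4-oxo-4H-pyran-2-yl)-2,4,6-trimethyl-7-oxabicyclo[4.1.0]hept-2-en-5-yl]-4-methylhept-6-en-3-one, via enol borinate 23 (not isolated), via borinate aldolate 24 (not isolated)
Conditions: (+)-Ipc2BOTf [from (−)-α-pinene], i-Pr2NEt, CH2Cl2, −78 °C; 21, −78 → −20 °C; H2O2, MeOH, pH 7 buffer, 0 °C
Reagents that add atoms: none
Why: Paterson boron aldol, in which the Z enol borinate 23 reacts through a chair Zimmerman–Traxler transition state to give the syn aldol and the isopinocampheyl ligands of the (+)-reagent are expected to select the aldehyde re face, giving (4R,5R); the enolate is pre-formed with amine present so the epoxide meets no free Lewis acid.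

**Compound list**
1 | 4-methylheptane-3,5-dione | CCC(=O)C(C)C(=O)CC | starting material
2 | methyl 2,4-dimethyl-3,5-dioxoheptanoate (stereoisomer/tautomer mixture) | CCC(=O)C(C)C(=O)C(C)C(=O)OC | intermediate
3 | 6-ethyl-4-hydroxy-3,5-dimethyl-2H-pyran-2-one | CCc1oc(=O)c(C)c(O)c1C | intermediate
4 | 2-ethyl-6-methoxy-3,5-dimethyl-4H-pyran-4-one | CCc1oc(OC)c(C)c(=O)c1C | intermediate
5 | prop-2-yn-1-ol | C#CCO | starting material
6 | 4-methyl-2,5-dihydro-1,2-oxamagnesole (cyclic alkenylmagnesium alkoxide) | CC1=C[Mg]OC1 | intermediate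
7 | (Z)-3-iodo-2-methylprop-2-en-1-ol | I/C=C(C)\CO | intermediate
8 | (Z)-3-iodo-2-methylprop-2-enal | I/C=C(C)\C=O | intermediate
9 | lithium (4Z)-5-iodo-2-(6-methoxy-3,5-dimethyl-4-oxo-4H-pyran-2-yl)-4-methylpent-4-en-3-olate (C2/C3 epimers) | I/C=C(C)\C(O[Li])C(C)c1oc(OC)c(C)c(=O)c1C | intermediate
10 | (4Z)-5-iodo-2-(6-methoxy-3,5-dimethyl-4-oxo-4H-pyran-2-yl)-4-methylpent-4-en-3-yl methanesulfonate (C2/C3 epimers) | I/C=C(C)\C(OS(C)(=O)=O)C(C)c1oc(OC)c(C)c(=O)c1C | intermediate
11 | 2-[(2E,4Z)-5-iodo-4-methylpenta-2,4-dien-2-yl]-6-methoxy-3,5-dimethyl-4H-pyran-4-one | I/C=C(C)\C=C(/C)c1oc(OC)c(C)c(=O)c1C | intermediate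
12 | pent-3-yn-1-ol | CC#CCCO | starting material
13 | tert-butyldimethyl(pent-3-yn-1-yloxy)silane | CC#CCCO[Si](C)(C)C(C)(C)C | intermediate
14 | chlorobis(cyclopentadienyl)[(2E)-5-(tert-butyldimethylsilyloxy)pent-2-en-2-yl]zirconium | C/C(=C\CCO[Si](C)(C)C(C)(C)C)[Zr](Cl)(C1C=CC=C1)C1C=CC=C1 | intermediate
15 | chloro[(2E)-5-(tert-butyldimethylsilyloxy)pent-2-en-2-yl]zinc | C/C(=C\CCO[Si](C)(C)C(C)(C)C)[Zn]Cl | intermediate
16 | 2-[(2E,4Z,6E)-9-(tert-butyldimethylsilyloxy)-4,6-dimethylnona-2,4,6-trien-2-yl]-6-methoxy-3,5-dimethyl-4H-pyran-4-one | CC(C)(C)[Si](C)(C)OCC/C=C(C)/C=C(C)\C=C(/C)c1oc(OC)c(C)c(=O)c1C | intermediate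
17 | 2-[(2E,4Z,6E)-9-hydroxy-4,6-dimethylnona-2,4,6-trien-2-yl]-6-methoxy-3,5-dimethyl-4H-pyran-4-one | OCC/C=C(C)/C=C(C)\C=C(/C)c1oc(OC)c(C)c(=O)c1C | intermediate
18 | (3E,5Z,7E)-8-(6-methoxy-3,5-dimethyl-4-oxo-4H-pyran-2-yl)-4,6-dimethylnona-3,5,7-trienal | O=CC/C=C(C)/C=C(C)\C=C(/C)c1oc(OC)c(C)c(=O)c1C | intermediate
19 | 2-[(1S,6R)-6-(6-methoxy-3,5-dimethyl-4-oxo-4H-pyran-2-yl)-2,4,6-trimethylcyclohexa-2,4-dien-1-yl]acetaldehyde (pyranonyl cis to CH2CHO) | O=CC[C@H]1C(C)=CC(C)=C[C@@]1(C)c1oc(OC)c(C)c(=O)c1C | intermediate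
20 | 2-[(1S,6R)-6-(6-methoxy-3,5-dimethyl-4-oxo-4H-pyran-2-yl)-2,4,6-trimethylcyclohexa-2,4-dien-1-yl]prop-2-enal | C=C(C=O)[C@H]1C(C)=CC(C)=C[C@@]1(C)c1oc(OC)c(C)c(=O)c1C | intermediate
21 | 2-[(1R,4R,5S,6S)-4-(6-methoxy-3,5-dimethyl-4-oxo-4H-pyran-2-yl)-2,4,6-trimethyl-7-oxabicyclo[4.1.0]hept-2-en-5-yl]prop-2-enal (oxirane anti to the acrolein group) | C=C(C=O)[C@H]1[C@]2(C)O[C@@H]2C(C)=C[C@@]1(C)c1oc(OC)c(C)c(=O)c1C | intermediate
22 | pentan-3-one | CCC(=O)CC | starting material
23 | (Z)-pent-2-en-3-yl di[(+)-isopinocampheyl]borinate | C/C=C(/CC)OB([C@H]1C[C@H]2C[C@@H]([C@@H]1C)C2(C)C)[C@H]1C[C@H]2C[C@@H]([C@@H]1C)C2(C)C | intermediate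
24 | di[(+)-isopinocampheyl]borinate ester of 25 at the C5 oxygen | C=C([C@H](OB([C@H]3C[C@H]4C[C@@H]([C@@H]3C)C4(C)C)[C@H]5C[C@H]6C[C@@H]([C@@H]5C)C6(C)C)[C@@H](C)C(=O)CC)[C@H]1[C@]2(C)O[C@@H]2C(C)=C[C@@]1(C)c1oc(OC)c(C)c(=O)c1C | intermediate
25 | (4R,5R)-5-hydroxy-6-[(1R,4R,5R,6S)-4-(6-methoxy-3,5-dimethyl-4-oxo-4H-pyran-2-yl)-2,4,6-trimethyl-7-oxabicyclo[4.1.0]hept-2-en-5-yl]-4-methylhept-6-en-3-one | C=C([C@H](O)[C@@H](C)C(=O)CC)[C@H]1[C@]2(C)O[C@@H]2C(C)=C[C@@]1(C)c1oc(OC)c(C)c(=O)c1C | target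

**Totals**
Total steps: 12. Longest linear sequence: 9 (steps 1, 2, 5, 7, 8, 9, 10, 11, 12).

**Three steps most likely to fail**

Step 10 (the proposed new reaction). The enamine may not accelerate the ring closure enough, the push–pull polyene may scramble its E/Z geometry, or the remote catalyst may give low ee. If only the sense of induction is wrong, the (R)-catalyst is used. The fallback uses known chemistry, sets out from 17 and comes back at 19. Triene alcohol 17 is heated in degassed o-xylene at 140 °C in the dark, where the thermal disrotatory 6π-electrocyclisation gives the racemic cis-2-[6-(pyranonyl)-2,4,6-trimethylcyclohexa-2,4-dien-1-yl]ethanol F1. Preparative chiral SFC gives the (1S,6R)-alcohol F2. Dess–Martin oxidation of F2 gives 19, which is methylenated to 20 with aqueous formaldehyde and pyrrolidine/propionic acid as in the second half of step 10.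

Step 11 (epoxidation). The two trisubstituted ring alkenes may not be differentiated well enough, and the vinyl epoxide is labile. The fallback sets out from 20 and comes back at 21, and delivers the oxygen by cycloaddition instead of electrophilic transfer. Sensitised photo-oxygenation (O2, tetraphenylporphyrin, hν, CH2Cl2, −78 °C) adds singlet oxygen [4+2] to the diene face anti to the acrolein and pyranonyl groups and gives the 2,3-dioxabicyclo[2.2.2]octene endoperoxide F3. Triphenylphosphine (CH2Cl2, −40 → 0 °C) attacks the peroxide oxygen on the less hindered secondary carbon, and the other oxygen closes by syn SN2′ displacement to give vinyl epoxide 21.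

Step 12 (aldol). The hindered 2-substituted acrolein may give modest reagent control, and the predicted sense of induction by the Ipc ligands needs checking on the first run (the antipodal reagent is the trivial correction). The fallback sets out from 21 and comes back at 25, using auxiliary control. Evans syn aldol of 21 with (R)-4-benzyl-3-propanoyl-1,3-oxazolidin-2-one (Bu2BOTf, Et3N, CH2Cl2, −78 → 0 °C) gives the (2R,3R)-syn imide F4. Transamidation (MeNHOMe·HCl, i-PrMgCl, THF, −20 °C) gives the Weinreb amide F5. Ethylmagnesium bromide (THF, 0 °C) then gives 25.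

**Further compounds**
F1 | step 10 | racemic cis-2-[6-(6-methoxy-3,5-dimethyl-4-oxo-4H-pyran-2-yl)-2,4,6-trimethylcyclohexa-2,4-dien-1-yl]ethanol | OCC[C@H]1C(C)=CC(C)=C[C@@]1(C)c1oc(OC)c(C)c(=O)c1C.OCC[C@@H]1C(C)=CC(C)=C[C@]1(C)c1oc(OC)c(C)c(=O)c1C
F2 | step 10 | 2-[(1S,6R)-6-(6-methoxy-3,5-dimethyl-4-oxo-4H-pyran-2-yl)-2,4,6-trimethylcyclohexa-2,4-dien-1-yl]ethanol | OCC[C@H]1C(C)=CC(C)=C[C@@]1(C)c1oc(OC)c(C)c(=O)c1C
F3 | step 11 | 2-[8-(6-methoxy-3,5-dimethyl-4-oxo-4H-pyran-2-yl)-1,5,8-trimethyl-2,3-dioxabicyclo[2.2.2]oct-5-en-7-yl]prop-2-enal, peroxide bridge anti to the acrolein and pyranonyl groups | C=C(C=O)[C@H]1[C@@]2(C)C=C(C)[C@H](OO2)[C@@]1(C)c1oc(OC)c(C)c(=O)c1C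
F4 | step 12 | (4R)-4-benzyl-3-[(2R,3R)-3-hydroxy-2-methyl-4-{(1R,4R,5R,6S)-4-(6-methoxy-3,5-dimethyl-4-oxo-4H-pyran-2-yl)-2,4,6-trimethyl-7-oxabicyclo[4.1.0]hept-2-en-5-yl}pent-4-enoyl]-1,3-oxazolidin-2-one | C=C([C@H](O)[C@@H](C)C(=O)N3[C@H](Cc4ccccc4)COC3=O)[C@H]1[C@]2(C)O[C@@H]2C(C)=C[C@@]1(C)c1oc(OC)c(C)c(=O)c1C
F5 | step 12 | (2R,3R)-3-hydroxy-N-methoxy-N,2-dimethyl-4-[(1R,4R,5R,6S)-4-(6-methoxy-3,5-dimethyl-4-oxo-4H-pyran-2-yl)-2,4,6-trimethyl-7-oxabicyclo[4.1.0]hept-2-en-5-yl]pent-4-enamide | C=C([C@H](O)[C@@H](C)C(=O)N(C)OC)[C@H]1[C@]2(C)O[C@@H]2C(C)=C[C@@]1(C)c1oc(OC)c(C)c(=O)c1C
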